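## The problem

The target, 5-[(8Z,12S,14Z)-12-hydroxyheptadeca-8,14-dien-1-yl]benzene-1,3-diol (20), is an unbranched C17 chain on a resorcinol ring. No rings have to be joined; the task is to assemble the chain (C1' benzylic to C17' methyl) with three independent stereo-elements: the Z-alkene C8'=C9', the S carbinol C12' and the Z-alkene C14'=C15'. The single stereocentre is insulated from both alkenes by methylene groups and lies eleven carbons from the arene. It can therefore neither be induced by anything in the molecule nor control anything, so it must come from the chiral pool or a reagent, and each alkene geometry needs its own stereospecific reaction. The two isolated Z-alkenes exclude hydrogenolysis and any late step that generates thiyl, iodine-atom or metal-hydride species able to scramble Z to E. The resorcinol is electron-rich (attacked by electrophilic halogen, oxidised at an anode, captures formaldehyde), and its hydroxyls need masking groups that leave without strong Lewis acid or hot nucleophile, which would endanger the homoallylic alcohol. The enabling feature is the segment C12'(O)–C11'–C10' ending at sp2 carbon C9': it has the pattern of C2–C4 of L-glutamic acid, with the side-chain carboxyl exactly where C9' is to be attached. Loss of that carboxyl gives a primary radical at C10' that can be joined to a preformed Z-alkenyl unit, provided the C14'=C15' alkene is still absent, since in the full chain that radical would have a 5-exo cyclisation path.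

## Retrosynthesis

**Phenol O–C bonds (20 from 19).** The last operation is removal of two methoxymethyl groups from 19. Methyl ethers were rejected: thiolates tend to stop after the first demethylation of a meta-dimethoxyarene because the phenoxide deactivates the second, and boron halides threaten the alkenes and the free alcohol. Formaldehyde acetals survive every organometallic, basic and reductive step and leave by acetal exchange in dilute methanolic acid. The forward step only has to spare two isolated alkenes and a secondary alcohol.

**C13'–C14' (19 from 18).** Cutting this bond removes the C14'=C15' alkene and four carbons and leaves the terminal epoxide 18. A Z-butenylcopper nucleophile made by syn carbocupration brings the alkene with fixed geometry. A cut through C14'=C15' by Wittig chemistry would need a one-carbon homologation to a β-oxygenated aldehyde. Alkynylation followed by semi-hydrogenation costs one more step and a hydrogenation beside the C8'=C9' alkene. The forward reaction must attack only the unsubstituted epoxide carbon, so the C12'–O bond and its configuration are not involved.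

**C13'–O activation and ketal (18 from 16 via 17, 16 from 15).** Epoxide 18 comes from diol 16 by sulfonylation of the primary hydroxyl (17) and closure by the C12' oxygen, which keeps its bond to carbon. Diol 16 is the hydrolysis product of dioxolane 15. The forward steps need primary-selective sulfonylation, and cleavage of an acetone ketal beside two aryl formaldehyde acetals.

**C9'–C10' (15 from 14 and 9), the strategic cut.** This sp2–sp3 bond divides the chain into the redox-active ester 14 (C10'–C13' with the stereocentre) and the Z-alkenyl iodide 9 (arene and C1'–C9').
- A Wittig cut through C8'=C9' would set the geometry in the fragment-joining step, with an E contaminant that cannot be removed from an oily lipid.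
- A polar alkylation at C10' would need three functional-group steps to turn the native carboxyl into a halide, and would usually be followed by a semi-reduction.
- An anodic cross-coupling of two acids would be statistical and would oxidise the arene.

The reductive decarboxylative route uses the carboxyl directly and transfers a geometry fixed beforehand. The forward reaction must capture the C10' radical at nickel faster than it is reduced or dimerises, and must retain the Z geometry of 9.

**Radical precursor (14 from 12 and 13; 12 from 11; 11 from 10).** Ester 14 is the N-hydroxyphthalimide (13) ester of acid 12. Acid 12 is the saponification product of methyl ester 11, and 11 is the ring-opened, ketalised form of the commercial amino-acid-derived lactone 10. Lactone 10 already holds C10'–C13' with C12' in the S configuration, and its carbonyl carbon is the atom to be expelled. Protecting C12'–O and C13'–O together as a ketal leaves no stereocentre next to a carbonyl and frees the diol in one step after the coupling.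

**Alkenyl iodide (9 from 8, 6, 5, 2 with 3, and 1).** Iodide 9 comes from iodoalkyne 8 by syn addition of two hydrogens, 8 from terminal alkyne 6 by metalation and iodination, and 6 from bromide 5 by displacement with a two-carbon acetylide. Bromide 5 comes from aryl bromide 2 and dibromide 3 by copper-catalysed coupling of the aryl Grignard reagent 4, and 2 from commercial bromoresorcinol 1. Each step is a standard reaction on an unhindered primary or aromatic centre. The only demands are mono-substitution of 3 and an iodination that does not touch the ring.

## Roads not taken

**Alternative 1: building the arene last by polyketide-type aromatisation.**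
- Cut: both ring bonds flanking the chain-bearing aryl carbon. The partners are the complete C18 ester A3, methyl (9Z,13S,15Z)-13-(tert-butyldimethylsilyloxy)octadeca-9,15-dienoate, and the triketide equivalent A2, methyl 3,5-dioxohexanoate.
- Forward step: the trianion of A2 is acylated at its terminal carbon by A3, and the triketo ester closes by aldol condensation and dehydration to the resorcylate A1, methyl 2,4-dihydroxy-6-[(8Z,12S,14Z)-12-(tert-butyldimethylsilyloxy)heptadeca-8,14-dien-1-yl]benzoate. Ester hydrolysis, decarboxylation and desilylation would follow.
- Merit: the ring is born as a free resorcinol, so no phenol protection is needed. In this respect it is better than the chosen plan, which spends steps 1 and 13 on protection.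
- Weak points: the chain problem is moved, not solved. A3 holds the stereocentre and both Z-alkenes and would take at least as many steps as 19. It is then consumed as an enolisable, unactivated electrophile in a reaction needing three equivalents of strong base, where self-condensation and proton transfer compete. Three further steps follow.
- Comparison: the chosen plan sets two cheap, reliable steps against the protection-free arene, and spends its late intermediates only in mild, near-neutral reactions.

**Alternative 2: enzymatic hydration of a natural fatty acid.**
- Cut: no chain C–C bond. C2–C18 of α-linolenic acid A5 already are C1'–C17' with both Z-alkenes in place.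
- Forward step: a fatty acid hydratase of the linoleate 13-hydratase type hydrates only the C12=C13 alkene of A5 and gives (9Z,13S,15Z)-13-hydroxyoctadeca-9,15-dienoic acid A4. The carboxyl of A4 could then be exchanged for a 3,5-dioxygenated aryl group by decarboxylative arylation of its redox-active ester, followed by deprotection.
- Merit: about four to five steps, both geometries for free, and the stereocentre from one catalytic, protecting-group-free step. In step count and material cost this road is clearly better than the chosen plan.
- Weak points: everything depends on one enzyme that is not a catalogue reagent. Its regioselectivity among three similar Z-alkenes, its S sense and its conversion are properties of the protein that cannot be adjusted. It works in dilute aqueous suspension, A4 must be separated from unconverted A5, and neither the enantiomer nor chain analogues are accessible.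
- Comparison: the chosen plan sets against the shorter sequence its use of purchasable reagents only, a stereocentre of certain configuration, access to either enantiomer, and free variation of both chain ends.

**Alternative 3: lithiation–borylation at C12'.**
- Cut: the C11'–C12' bond.
- Forward step: (Z)-hex-3-enyl N,N-diisopropylcarbamate A7 is deprotonated enantioselectively at its oxygen-bearing carbon by a chiral diamine–alkyllithium base. The lithiated carbamate adds to boron of the homoallylic pinacol boronate A8, and 1,2-metallate rearrangement with loss of carbamate gives the secondary boronate A6, 2-[(8Z,12S,14Z)-1-(3,5-dimethoxyphenyl)heptadeca-8,14-dien-12-yl]-4,4,5,5-tetramethyl-1,3,2-dioxaborolane. Oxidation with retention and demethylation follow.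
- Merit: it is more convergent. The stereocentre is formed in the joining step, and the C14'=C15' alkene comes with fixed geometry from a commodity alcohol, so the epoxide and cuprate steps disappear. The endgame is shorter than in the chosen plan.
- Weak points: the C12' configuration rests on a stoichiometric chiral diamine at low temperature, and a minor enantiomer could not be removed from an oily lipid. A8 carries the other Z-alkene, is two carbons longer than 9, and needs at least as many steps plus a borylation. Its methyl ethers bring back the exhaustive demethylation problem unless the arene is reprotected.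
- Comparison: overall length is similar. The chosen plan sets against the better convergence a stereocentre bought enantiopure, no cryogenic stoichiometric chiral reagent, and a coupling handle (a carboxylic acid) that needs no prior redox adjustment.

Key step: step 9

Assumption: chain carbons are numbered C1' (benzylic) to C17' (methyl); 1 and 10 are taken as catalogue compounds, 10 being the S lactone of the L-glutamic acid series.

## Route

Step 1
Reactants: 1 5-bromobenzene-1,3-diol
Product: 2 1-bromo-3,5-bis(methoxymethoxy)benzene
Conditions: MOMCl (2.5 equiv), i-Pr2NEt (3 equiv), CH2Cl2, 0 °C → rt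
Reagents that add atoms: chloromethyl methyl ether, COCCl
Why: O-alkylation of both phenols by an α-chloro ether (Williamson-type); the formaldehyde acetals tolerate all later organometallic, basic and reductive steps and leave under mild acid at the end.

Step 2
Reactants: 2 1-bromo-3,5-bis(methoxymethoxy)benzene; 3 1,7-dibromoheptane
Product: 5 1-(7-bromoheptyl)-3,5-bis(methoxymethoxy)benzene, via arylmagnesium bromide 4 (not isolated)
Conditions: Mg, THF, 50 °C (1,2-dibromoethane to start); then 3 (3 equiv), Li2CuCl4 (3 mol %), THF/N-methylpyrrolidone, 0 °C → rt
Reagents that add atoms: none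
Why: Magnesium insertion gives the aryl Grignard reagent, and copper-catalysed (Kochi-type) sp2–sp3 coupling with a primary bromide forms the aryl–C1' bond; a threefold excess of the dibromide should hold back double arylation.

Step 3
Reactants: 5 1-(7-bromoheptyl)-3,5-bis(methoxymethoxy)benzene
Product: 6 1,3-bis(methoxymethoxy)-5-(non-8-yn-1-yl)benzene
Conditions: HC≡CLi·H2NCH2CH2NH2 (1.5 equiv), DMSO, 5 °C → rt
Reagents that add atoms: lithium acetylide ethylenediamine complex, [Li]C#C.NCCN
Why: SN2 alkylation of lithium acetylide by an unhindered primary bromide in a dipolar aprotic solvent adds C8' and C9'.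

Step 4
Reactants: 6 1,3-bis(methoxymethoxy)-5-(non-8-yn-1-yl)benzene
Product: 8 1-(9-iodonon-8-yn-1-yl)-3,5-bis(methoxymethoxy)benzene, via lithium alkynide 7 (not isolated)
Conditions: n-BuLi (1.05 equiv), THF, −78 °C; then I2 (1.1 equiv), −78 → 0 °C
Reagents that add atoms: iodine, II
Why: Deprotonation of the terminal alkyne (far more acidic than any ring C–H at −78 °C) and iodination of the alkynyllithium; this avoids electrophilic iodinating agents, which would attack the electron-rich ring.

Step 5
Reactants: 8 1-(9-iodonon-8-yn-1-yl)-3,5-bis(methoxymethoxy)benzene
Product: 9 1-[(8Z)-9-iodonon-8-en-1-yl]-3,5-bis(methoxymethoxy)benzene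
Conditions: 2-nitrobenzenesulfonylhydrazide (2 equiv), Et3N, THF/i-PrOH, rt, dark
Reagents that add atoms: none
Why: Diimide reduction: concerted syn transfer of two hydrogens to the iodoalkyne places chain and iodine cis and so fixes the Z geometry; no metal hydride is present that could cleave the C–I bond.

Step 6
Reactants: 10 (5S)-5-(hydroxymethyl)dihydrofuran-2(3H)-one
Product: 11 methyl 3-[(4S)-2,2-dimethyl-1,3-dioxolan-4-yl]propanoate
Conditions: 2,2-dimethoxypropane, MeOH, p-toluenesulfonic acid monohydrate (5 mol %), rt; NaHCO3 quench
Reagents that add atoms: 2,2-dimethoxypropane, COC(C)(C)OC; methanol, CO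
Why: Acid-catalysed lactone methanolysis is an unfavourable equilibrium that is pulled to the open form by transketalisation of the liberated 1,2-diol; the stereocentre is not involved and stays S.

Step 7
Reactants: 11 methyl 3-[(4S)-2,2-dimethyl-1,3-dioxolan-4-yl]propanoate
Product: 12 3-[(4S)-2,2-dimethyl-1,3-dioxolan-4-yl]propanoic acid
Conditions: LiOH·H2O, THF/H2O, 0 °C → rt; then cold 1 M HCl to pH 4, extraction, used at once
Reagents that add atoms: lithium hydroxide monohydrate, [Li+].[OH-].O
Why: Ester saponification; acidification stops at pH 4 and the acid is not stored, because stronger acid would strip the ketal and re-close the lactone.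

Step 8
Reactants: 12 3-[(4S)-2,2-dimethyl-1,3-dioxolan-4-yl]propanoic acid; 13 N-hydroxyphthalimide
Product: 14 1,3-dioxoisoindolin-2-yl 3-[(4S)-2,2-dimethyl-1,3-dioxolan-4-yl]propanoate
Conditions: N,N′-diisopropylcarbodiimide, 4-(dimethylamino)pyridine (10 mol %), CH2Cl2, 0 °C → rt
Reagents that add atoms: none
Why: Carbodiimide (Steglich-type) esterification gives the redox-active ester under neutral conditions that leave the ketal intact.

Step 9
Reactants: 14 1,3-dioxoisoindolin-2-yl 3-[(4S)-2,2-dimethyl-1,3-dioxolan-4-yl]propanoate; 9 1-[(8Z)-9-iodonon-8-en-1-yl]-3,5-bis(methoxymethoxy)benzene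
Product: 15 (4S)-4-{(3Z)-11-[3,5-bis(methoxymethoxy)phenyl]undec-3-en-1-yl}-2,2-dimethyl-1,3-dioxolane
Conditions: NiCl2·6H2O (20 mol %), 2,2′-bipyridine (20 mol %), AgNO3 (0.3 equiv), DMF, rt, undivided cell, Mg anode, reticulated vitreous carbon cathode, constant current; 14 (1.5 equiv)
Reagents that add atoms: none
Why: Cathodic reduction turns the divalent nickel–bipyridine precatalyst into low-valent nickel, which adds oxidatively to the C–I bond of 9 with retention of the Z geometry. Electron transfer from low-valent nickel (or from the silver-coated cathode) to the N-acyloxyphthalimide 14 fragments it to CO2, phthalimide anion and the primary radical at C10'. The alkenylnickel species captures this radical, and reductive elimination from the resulting trivalent nickel centre forms the C9'–C10' sp2–sp3 bond, while the sacrificial magnesium anode supplies the electrons. The closest known reaction type is the nickel-electrocatalytic decarboxylative alkenylation of redox-active esters with alkenyl halides at a cathode with a sacrificial anode, a known process for primary acids and alkenyl iodides. No ring closes and no stereocentre is created; the alkene geometry is set beforehand in 9 and is carried through because neither oxidative addition nor reductive elimination breaks the π bond. The step needs cross-coupling to outrun radical reduction, radical dimerisation and diene formation from 9, which an excess of 14, a high nickel loading and a low current density should secure by keeping the radical concentration below that of the alkenylnickel trap. The substrate removes the other dangers: the C14'=C15' alkene is not yet present, so the C10' radical has no 5-exo partner; the C12' stereocentre lies two carbons away inside a ketal; and the reductive medium leaves the electron-rich aryl acetals untouched.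

Step 10
Reactants: 15 (4S)-4-{(3Z)-11-[3,5-bis(methoxymethoxy)phenyl]undec-3-en-1-yl}-2,2-dimethyl-1,3-dioxolane
Product: 16 (2S,5Z)-13-[3,5-bis(methoxymethoxy)phenyl]tridec-5-ene-1,2-diol
Conditions: AcOH/H2O (4:1), rt
Reagents that add atoms: none
Why: Acid-catalysed ketal hydrolysis; the isopropylidene ketal ionises through a tertiary oxocarbenium ion far more readily than the aryl formaldehyde acetals, which need mineral acid, so aqueous acetic acid should free the diol alone.

Step 11
Reactants: 16 (2S,5Z)-13-[3,5-bis(methoxymethoxy)phenyl]tridec-5-ene-1,2-diol
Product: 18 (2S)-2-{(3Z)-11-[3,5-bis(methoxymethoxy)phenyl]undec-3-en-1-yl}oxirane, via primary tosylate 17 (not isolated)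
Conditions: TsCl (1.05 equiv), Et3N, Bu2SnO (2 mol %), CH2Cl2, 0 °C → rt; then K2CO3, MeOH, rt
Reagents that add atoms: none
Why: Tin-acetal-catalysed sulfonylation is selective for the primary hydroxyl, and the C12' alkoxide then displaces the tosylate at C13' (intramolecular Williamson closure, 3-exo-tet); the C12'–O bond is never broken, so the S configuration is retained.

Step 12
Reactants: 18 (2S)-2-{(3Z)-11-[3,5-bis(methoxymethoxy)phenyl]undec-3-en-1-yl}oxirane
Product: 19 (8Z,12S,14Z)-1-[3,5-bis(methoxymethoxy)phenyl]heptadeca-8,14-dien-12-ol
Conditions: EtLi (4 equiv), CuBr·SMe2 (2 equiv), Et2O, −35 °C; HC≡CH (4 equiv), −50 → −25 °C; then 18, Et2O/THF, −30 → 0 °C; aq NH4Cl/NH3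
Reagents that add atoms: ethyllithium, [Li]CC; acetylene, C#C (combined in the flask with CuBr·SMe2 to lithium di[(Z)-but-1-enyl]cuprate, [Li+].CC/C=C\[Cu-]/C=C\CC)
Why: Syn carbocupration of acetylene by lithium diethylcuprate gives the Z-dialkenylcuprate of fixed geometry, which opens the terminal epoxide by SN2 attack at the unsubstituted carbon C13'; C12' is not involved and stays S.

Step 13
Reactants: 19 (8Z,12S,14Z)-1-[3,5-bis(methoxymethoxy)phenyl]heptadeca-8,14-dien-12-ol
Product: 20 5-[(8Z,12S,14Z)-12-hydroxyheptadeca-8,14-dien-1-yl]benzene-1,3-diol
Conditions: HCl (3 M in MeOH), MeOH, rt → 40 °C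
Reagents that add atoms: none
Why: Acid-catalysed acetal exchange with methanol removes both methoxymethyl groups as dimethoxymethane, which keeps the formaldehyde equivalent away from the electron-rich ring; isolated Z-alkenes and the secondary alcohol are inert to dilute methanolic acid.

## Compound list

1 | 5-bromobenzene-1,3-diol | Oc1cc(O)cc(Br)c1 | starting material
2 | 1-bromo-3,5-bis(methoxymethoxy)benzene | COCOc1cc(OCOC)cc(Br)c1 | intermediate
3 | 1,7-dibromoheptane | BrCCCCCCCBr | starting material
4 | [3,5-bis(methoxymethoxy)phenyl]magnesium bromide | COCOc1cc(OCOC)cc([Mg]Br)c1 | intermediate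
5 | 1-(7-bromoheptyl)-3,5-bis(methoxymethoxy)benzene | COCOc1cc(OCOC)cc(CCCCCCCBr)c1 | intermediate
6 | 1,3-bis(methoxymethoxy)-5-(non-8-yn-1-yl)benzene | COCOc1cc(OCOC)cc(CCCCCCCC#C)c1 | intermediate
7 | {9-[3,5-bis(methoxymethoxy)phenyl]non-1-yn-1-yl}lithium | COCOc1cc(OCOC)cc(CCCCCCCC#C[Li])c1 | intermediate
8 | 1-(9-iodonon-8-yn-1-yl)-3,5-bis(methoxymethoxy)benzene | COCOc1cc(OCOC)cc(CCCCCCCC#CI)c1 | intermediate
9 | 1-[(8Z)-9-iodonon-8-en-1-yl]-3,5-bis(methoxymethoxy)benzene | COCOc1cc(OCOC)cc(CCCCCCC/C=C\I)c1 | intermediate
10 | (5S)-5-(hydroxymethyl)dihydrofuran-2(3H)-one | OC[C@@H]1CCC(=O)O1 | starting material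
11 | methyl 3-[(4S)-2,2-dimethyl-1,3-dioxolan-4-yl]propanoate | COC(=O)CC[C@H]1COC(C)(C)O1 | intermediate
12 | 3-[(4S)-2,2-dimethyl-1,3-dioxolan-4-yl]propanoic acid | OC(=O)CC[C@H]1COC(C)(C)O1 | intermediate
13 | N-hydroxyphthalimide | O=C1c2ccccc2C(=O)N1O | starting material
14 | 1,3-dioxoisoindolin-2-yl 3-[(4S)-2,2-dimethyl-1,3-dioxolan-4-yl]propanoate | O=C(CC[C@H]1COC(C)(C)O1)ON1C(=O)c2ccccc2C1=O | intermediate
15 | (4S)-4-{(3Z)-11-[3,5-bis(methoxymethoxy)phenyl]undec-3-en-1-yl}-2,2-dimethyl-1,3-dioxolane | COCOc1cc(OCOC)cc(CCCCCCC/C=C\CC[C@H]2COC(C)(C)O2)c1 | intermediate
16 | (2S,5Z)-13-[3,5-bis(methoxymethoxy)phenyl]tridec-5-ene-1,2-diol | COCOc1cc(OCOC)cc(CCCCCCC/C=C\CC[C@H](O)CO)c1 | intermediate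
17 | (2S,5Z)-13-[3,5-bis(methoxymethoxy)phenyl]-2-hydroxytridec-5-en-1-yl 4-methylbenzenesulfonate | COCOc1cc(OCOC)cc(CCCCCCC/C=C\CC[C@H](O)COS(=O)(=O)c2ccc(C)cc2)c1 | intermediate
18 | (2S)-2-{(3Z)-11-[3,5-bis(methoxymethoxy)phenyl]undec-3-en-1-yl}oxirane | COCOc1cc(OCOC)cc(CCCCCCC/C=C\CC[C@H]2CO2)c1 | intermediate
19 | (8Z,12S,14Z)-1-[3,5-bis(methoxymethoxy)phenyl]heptadeca-8,14-dien-12-ol | CC/C=C\C[C@@H](O)CC/C=C\CCCCCCCc1cc(OCOC)cc(OCOC)c1 | intermediate
20 | 5-[(8Z,12S,14Z)-12-hydroxyheptadeca-8,14-dien-1-yl]benzene-1,3-diol | CC/C=C\C[C@@H](O)CC/C=C\CCCCCCCc1cc(O)cc(O)c1 | target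

## Step count and least certain steps

Total: 13 steps. Longest linear sequence: 10 steps (steps 1–5 and 9–13, from 1). The radical precursor 14 is reached in 3 steps from 10.

**Step 9 (key step).** The most likely failure is loss of the C10' radical by hydrogen abstraction from DMF or by dimerisation before nickel captures it. Partial Z to E erosion is the second risk, if the alkenylnickel intermediate lives long enough to isomerise. Both depend on the balance of radical generation and nickel turnover, which current density only partly controls. Fallback: a Wittig olefination that forms C8'=C9' instead; it sets out from 2 and 11 and comes back at 15. Grignard reagent 4, made from 2 as in step 2, is coupled with 1,8-dibromooctane under the same copper catalysis to give 1-(8-bromooctyl)-3,5-bis(methoxymethoxy)benzene F1. PPh3 in refluxing MeCN converts it into {8-[3,5-bis(methoxymethoxy)phenyl]octyl}triphenylphosphonium bromide F2. Ester 11 is reduced with i-Bu2AlH at −78 °C to 3-[(4S)-2,2-dimethyl-1,3-dioxolan-4-yl]propanal F3. The ylide from F2 (NaN(SiMe3)2, THF, −78 °C) and F3 should give 15 under salt-free conditions, with Z selectivity that is high but not complete.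

**Step 5.** Over-reduction of the alkenyl iodide to the saturated iodide, or incomplete conversion, would leave contaminants that do not separate from 9, because diimide discriminates between alkyne and alkene only kinetically. Fallback: hydroboration and protonolysis, from 8 back to 9. Dicyclohexylborane (THF, 0 °C) adds syn to 8 to give {(1Z)-9-[3,5-bis(methoxymethoxy)phenyl]-1-iodonon-1-en-1-yl}dicyclohexylborane F4, and AcOH replaces boron by hydrogen with retention; no saturated by-product can form.

**Step 2.** Halogen–magnesium exchange, biaryl formation and arylation at both ends of 3 may compete, since aryl Grignard reagents couple less cleanly than alkyl ones under copper catalysis. Fallback: alkynylation, hydrogenation and bromination, from 2 back to 5. Sonogashira coupling of 2 with hept-6-yn-1-ol (PdCl2(PPh3)2, CuI, Et3N, 70 °C) gives 7-[3,5-bis(methoxymethoxy)phenyl]hept-6-yn-1-ol F5. Hydrogenation (H2, Pd/C, EtOAc) gives 7-[3,5-bis(methoxymethoxy)phenyl]heptan-1-ol F6, and CBr4/PPh3 in CH2Cl2 gives 5.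

**Step 10.** Partial loss of the aryl methoxymethyl groups during ketal hydrolysis would give mixtures, because the selectivity rests on a rate difference between two acetal types. Fallback: global deprotection and phenol-selective reprotection, from 15 back to 16. Methanolic HCl removes all three acetals to give 5-[(8Z,12S)-12,13-dihydroxytridec-8-en-1-yl]benzene-1,3-diol F7. MOMCl with K2CO3 in acetone then alkylates only the phenoxides and returns 16.

**Step 12.** Incomplete carbocupration would leave ethyl groups on copper that transfer to the epoxide, and excess acetylene or warming would cause oligomerisation to dienyl cuprates; either erodes yield and purity. Fallback: alkynylation and semi-hydrogenation, from 18 back to 19. Lithium but-1-ynide with BF3·OEt2 (THF, −78 °C) opens 18 at C13' to give (8Z,12S)-1-[3,5-bis(methoxymethoxy)phenyl]heptadec-8-en-14-yn-12-ol F8. Hydrogenation over Pd/CaCO3 poisoned with Pb(OAc)2 and quinoline should give 19.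

## Further compounds

F1 | step 9 | 1-(8-bromooctyl)-3,5-bis(methoxymethoxy)benzene | COCOc1cc(OCOC)cc(CCCCCCCCBr)c1
F2 | step 9 | {8-[3,5-bis(methoxymethoxy)phenyl]octyl}triphenylphosphonium bromide | COCOc1cc(OCOC)cc(CCCCCCCC[P+](c2ccccc2)(c2ccccc2)c2ccccc2)c1.[Br-]
F3 | step 9 | 3-[(4S)-2,2-dimethyl-1,3-dioxolan-4-yl]propanal | O=CCC[C@H]1COC(C)(C)O1
F4 | step 5 | {(1Z)-9-[3,5-bis(methoxymethoxy)phenyl]-1-iodonon-1-en-1-yl}dicyclohexylborane | COCOc1cc(OCOC)cc(CCCCCCC/C=C(\I)B(C2CCCCC2)C2CCCCC2)c1
F5 | step 2 | 7-[3,5-bis(methoxymethoxy)phenyl]hept-6-yn-1-ol | COCOc1cc(OCOC)cc(C#CCCCCCO)c1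
F6 | step 2 | 7-[3,5-bis(methoxymethoxy)phenyl]heptan-1-ol | COCOc1cc(OCOC)cc(CCCCCCCO)c1
F7 | step 10 | 5-[(8Z,12S)-12,13-dihydroxytridec-8-en-1-yl]benzene-1,3-diol | Oc1cc(O)cc(CCCCCCC/C=C\CC[C@H](O)CO)c1
F8 | step 12 | (8Z,12S)-1-[3,5-bis(methoxymethoxy)phenyl]heptadec-8-en-14-yn-12-ol | CCC#CC[C@@H](O)CC/C=C\CCCCCCCc1cc(OCOC)cc(OCOC)c1
A1 | alternative 1 | methyl 2,4-dihydroxy-6-[(8Z,12S,14Z)-12-(tert-butyldimethylsilyloxy)heptadeca-8,14-dien-1-yl]benzoate | CC/C=C\C[C@@H](O[Si](C)(C)C(C)(C)C)CC/C=C\CCCCCCCc1cc(O)cc(O)c1C(=O)OC
A2 | alternative 1 | methyl 3,5-dioxohexanoate | COC(=O)CC(=O)CC(C)=O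
A3 | alternative 1 | methyl (9Z,13S,15Z)-13-(tert-butyldimethylsilyloxy)octadeca-9,15-dienoate | CC/C=C\C[C@@H](O[Si](C)(C)C(C)(C)C)CC/C=C\CCCCCCCC(=O)OC
A4 | alternative 2 | (9Z,13S,15Z)-13-hydroxyoctadeca-9,15-dienoic acid | CC/C=C\C[C@@H](O)CC/C=C\CCCCCCCC(=O)O
A5 | alternative 2 | α-linolenic acid, (9Z,12Z,15Z)-octadeca-9,12,15-trienoic acid | CC/C=C\C/C=C\C/C=C\CCCCCCCC(=O)O
A6 | alternative 3 | 2-[(8Z,12S,14Z)-1-(3,5-dimethoxyphenyl)heptadeca-8,14-dien-12-yl]-4,4,5,5-tetramethyl-1,3,2-dioxaborolane | CC/C=C\C[C@@H](B1OC(C)(C)C(C)(C)O1)CC/C=C\CCCCCCCc1cc(OC)cc(OC)c1
A7 | alternative 3 | (Z)-hex-3-en-1-yl N,N-diisopropylcarbamate | CC/C=C\CCOC(=O)N(C(C)C)C(C)C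
A8 | alternative 3 | 2-[(3Z)-11-(3,5-dimethoxyphenyl)undec-3-en-1-yl]-4,4,5,5-tetramethyl-1,3,2-dioxaborolane | CC1(C)OB(CC/C=C\CCCCCCCc2cc(OC)cc(OC)c2)OC1(C)C
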